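## Retrosynthetic overview

1. End game: the target comes from an 8-hydroxy germacranolide by O8 angeloylation, O9 desilylation and acetylation, and O3 desilylation.
2. Key step, second ring (ten-membered carbocycle): the C7–C8 bond is closed by an intramolecular chromium Barbier (Nozaki–Hiyama) allylation of an α-silyloxy aldehyde by an α-(bromomethyl)butenolide. This one step makes the ring, the exocyclic methylene and the C7 and C8 stereocentres, and leaves O8 free.
3. First ring (butenolide carrying C6): Pd-catalysed carbonylative lactonisation of a Z-iodoallylic alcohol, made by directed hydroalumination–iodination of a propargylic alcohol from asymmetric alkynylation of the C6 enal.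
4. Open chain: Z-selective Wittig (C1=C10) between a C1–C6 phosphonium salt (C3 from an acetate aldol on an acetal-masked enal) and a C8–C10 methyl ketone from methyl (R)-glycerate acetonide (C9).

Assumption: the SMILES is read as the 6,12-germacranolide with 3S,6R,7S,8R,9S centres, a Z C1=C10 olefin, an E C4=C5 olefin and the angelate ((Z)-2-methylbut-2-enoate) on O8; germacrane numbering is used for positions; TBS = tert-butyldimethylsilyl, TES = triethylsilyl, PMB = 4-methoxybenzyl, HYTRA = 2-hydroxy-1,2,2-triphenylethyl acetate.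

## Route

Step 1
Reactants: 1 2,2-dimethoxyacetaldehyde; 2 propanal
Product: 3 (E)-4,4-dimethoxy-2-methylbut-2-enal
Conditions: piperidine (10 mol%), AcOH (10 mol%), toluene, 60 °C, slow addition of 2
Reagents that add atoms: none
Why: Amine-catalysed crossed aldol condensation in which only propanal can form the enamine and the non-enolisable acetal aldehyde is the acceptor; dehydration gives the thermodynamically favoured E-enal and no stereocentre is formed.

Step 2
Reactants: 3 (E)-4,4-dimethoxy-2-methylbut-2-enal; 4 (S)-HYTRA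
Product: 6 (S)-2-hydroxy-1,2,2-triphenylethyl (3S,4E)-3-hydroxy-6,6-dimethoxy-4-methylhex-4-enoate, via magnesium enolate 5 (not isolated)
Conditions: 4, LiN(iPr)2 (2.2 equiv), THF, −78 to 0 °C; MgBr2·OEt2, −78 °C; then 3, THF/2-methylbutane, −115 °C; aqueous work-up
Reagents that add atoms: none
Why: Braun acetate aldol addition in which the doubly deprotonated (S)-HYTRA, transmetalated to magnesium, attacks the Si face of the aldehyde under auxiliary control and sets C3 as S, the minor epimer being removed by recrystallisation of the adduct.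

Step 3
Reactants: 6 (S)-2-hydroxy-1,2,2-triphenylethyl (3S,4E)-3-hydroxy-6,6-dimethoxy-4-methylhex-4-enoate
Product: 7 (S)-2-hydroxy-1,2,2-triphenylethyl (3S,4E)-3-(TBSO)-6,6-dimethoxy-4-methylhex-4-enoate
Conditions: TBSCl, imidazole, DMAP (cat.), DMF, 35 °C
Reagents that add atoms: tert-butyl(chloro)dimethylsilane, CC(C)(C)[Si](C)(C)Cl
Why: Imidazole-promoted silyl ether formation at the secondary allylic alcohol, the hindered tertiary carbinol of the auxiliary staying free.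

Step 4
Reactants: 7 (S)-2-hydroxy-1,2,2-triphenylethyl (3S,4E)-3-(TBSO)-6,6-dimethoxy-4-methylhex-4-enoate
Product: 8 (3S,4E)-3-(TBSO)-6,6-dimethoxy-4-methylhex-4-en-1-ol
Conditions: LiAlH4, THF, 0 °C; aqueous work-up
Reagents that add atoms: none
Why: Hydride reduction of the ester to the primary alcohol releases the recoverable auxiliary diol and touches neither the acetal nor the silyl ether.

Step 5
Reactants: 8 (3S,4E)-3-(TBSO)-6,6-dimethoxy-4-methylhex-4-en-1-ol
Product: 9 (3S,4E)-3-(TBSO)-1-iodo-6,6-dimethoxy-4-methylhex-4-ene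
Conditions: PPh3, iodine, imidazole, CH2Cl2, 0 °C
Reagents that add atoms: iodine, [I][I]
Why: Garegg–Samuelsson (Appel-type) iodination converts the only free, primary alcohol into the iodide by SN2 displacement of the oxyphosphonium, imidazole keeping the medium non-acidic for the acetal.

Step 6
Reactants: 9 (3S,4E)-3-(TBSO)-1-iodo-6,6-dimethoxy-4-methylhex-4-ene
Product: 10 [(3S,4E)-3-(TBSO)-6,6-dimethoxy-4-methylhex-4-en-1-yl]triphenylphosphonium iodide
Conditions: PPh3 (1.5 equiv), iPr2NEt (5 mol%), MeCN, 80 °C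
Reagents that add atoms: triphenylphosphine, c1ccc(cc1)P(c1ccccc1)c1ccccc1
Why: SN2 quaternisation of triphenylphosphine by the primary iodide (phosphonium salt formation), a trace of amine guarding the acetal.

Step 7
Reactants: 11 methyl (R)-2,2-dimethyl-1,3-dioxolane-4-carboxylate
Product: 13 (R)-1-(2,2-dimethyl-1,3-dioxolan-4-yl)ethan-1-one, via Weinreb amide 12 (not isolated)
Conditions: MeNH(OMe)·HCl, iPrMgCl, THF, −20 °C; then MeMgBr, −20 to 0 °C; aqueous work-up
Reagents that add atoms: methylmagnesium bromide, C[Mg]Br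
Why: One-pot Weinreb ketone synthesis (ester aminolysis by the magnesium amide, then Grignard addition to the chelated N-methoxy-N-methylamide), which stops at the ketone and leaves the α-stereocentre (future C9) untouched.

Step 8
Reactants: 10 [(3S,4E)-3-(TBSO)-6,6-dimethoxy-4-methylhex-4-en-1-yl]triphenylphosphonium iodide; 13 (R)-1-(2,2-dimethyl-1,3-dioxolan-4-yl)ethan-1-one
Product: 15 (4S)-4-[(2Z,5S,6E)-5-(TBSO)-8,8-dimethoxy-6-methylocta-2,6-dien-2-yl]-2,2-dimethyl-1,3-dioxolane, via phosphonium ylide 14 (not isolated)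
Conditions: 10 (1.3 equiv), NaN(SiMe3)2, THF, −78 to 0 °C; then 13, −78 °C to rt
Reagents that add atoms: none
Why: Wittig olefination of a salt-free unstabilised ylide with an α-alkoxy methyl ketone (Still's Z-selective variant) places C2 cis to the oxygenated C9 and gives the Z-trisubstituted C1=C10 olefin without creating a stereocentre.

Step 9
Reactants: 15 (4S)-4-[(2Z,5S,6E)-5-(TBSO)-8,8-dimethoxy-6-methylocta-2,6-dien-2-yl]-2,2-dimethyl-1,3-dioxolane
Product: 16 (2E,4S,6Z,8S)-4-(TBSO)-8,9-dihydroxy-3,7-dimethylnona-2,6-dienal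
Conditions: AcOH/THF/H2O (3:1:1), 45 °C
Reagents that add atoms: water, O
Why: Acid-catalysed hydrolysis in which aqueous acetic acid cleaves both the allylic dimethyl acetal and the terminal isopropylidene ketal while the secondary TBS ether survives, unmasking the C6 enal and the 8,9-diol in one operation.

Step 10
Reactants: 16 (2E,4S,6Z,8S)-4-(TBSO)-8,9-dihydroxy-3,7-dimethylnona-2,6-dienal
Product: 17 (2E,4S,6Z,8S)-4-(TBSO)-3,7-dimethyl-8,9-bis(TESO)nona-2,6-dienal
Conditions: TESCl (2.5 equiv), imidazole, CH2Cl2, 0 °C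
Reagents that add atoms: chlorotriethylsilane, CC[Si](Cl)(CC)CC
Why: Imidazole-promoted silylation of both hydroxyls gives a primary TES ether (later oxidised directly) and a secondary TES ether (later removed selectively beside TBS).

Step 11
Reactants: 17 (2E,4S,6Z,8S)-4-(TBSO)-3,7-dimethyl-8,9-bis(TESO)nona-2,6-dienal; 18 4-methoxybenzyl propargyl ether
Product: 20 (4R,5E,7S,9Z,11S)-7-(TBSO)-1-(PMBO)-6,10-dimethyl-11,12-bis(TESO)dodeca-5,9-dien-2-yn-4-ol, via alkynylzinc 19 (not isolated)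
Conditions: 18 (3 equiv), Me2Zn (3 equiv), (S,S)-ProPhenol (20 mol%), Ph3PO (40 mol%), toluene, 4 °C; then 17; aqueous work-up
Reagents that add atoms: none
Why: Zinc–ProPhenol-catalysed asymmetric alkynylation of an enal (Trost alkynylation), in which the ligand delivers the alkynylzinc to the Si face of the aldehyde and sets C6 as R (the sense is to be confirmed by Mosher analysis, the antipodal ligand giving the epimer).

Step 12
Reactants: 20 (4R,5E,7S,9Z,11S)-7-(TBSO)-1-(PMBO)-6,10-dimethyl-11,12-bis(TESO)dodeca-5,9-dien-2-yn-4-ol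
Product: 22 (2Z,4R,5E,7S,9Z,11S)-7-(TBSO)-2-iodo-1-(PMBO)-6,10-dimethyl-11,12-bis(TESO)dodeca-2,5,9-trien-4-ol, via vinylaluminate 21 (not isolated)
Conditions: NaAlH2(OCH2CH2OMe)2, THF, 0 °C to rt; then iodine, THF, −78 °C; aqueous work-up
Reagents that add atoms: iodine, [I][I]
Why: Hydroxyl-directed trans-hydroalumination of the propargylic alcohol followed by iodinolysis with retention puts H on C7 and iodine on C11 cis to C6, the Z geometry needed for lactonisation.

Step 13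
Reactants: 22 (2Z,4R,5E,7S,9Z,11S)-7-(TBSO)-2-iodo-1-(PMBO)-6,10-dimethyl-11,12-bis(TESO)dodeca-2,5,9-trien-4-ol
Product: 23 (5R)-5-[(1E,3S,5Z,7S)-3-(TBSO)-2,6-dimethyl-7,8-bis(TESO)octa-1,5-dien-1-yl]-3-[(PMBO)methyl]furan-2(5H)-one
Conditions: PdCl2(PPh3)2 (5 mol%), K2CO3, CO (1 atm), THF, 45 °C
Reagents that add atoms: carbon monoxide, [C-]#[O+]
Why: Palladium-catalysed carbonylative lactonisation of a Z-γ-iodo allylic alcohol (oxidative addition to zerovalent palladium formed in situ, CO insertion, capture of the acylpalladium by the C6 hydroxyl) builds the butenolide without touching C6.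

Step 14
Reactants: 23 (5R)-5-[(1E,3S,5Z,7S)-3-(TBSO)-2,6-dimethyl-7,8-bis(TESO)octa-1,5-dien-1-yl]-3-[(PMBO)methyl]furan-2(5H)-one
Product: 24 (5R)-5-[(1E,3S,5Z,7S)-3-(TBSO)-2,6-dimethyl-7,8-bis(TESO)octa-1,5-dien-1-yl]-3-(hydroxymethyl)furan-2(5H)-one
Conditions: DDQ (1.3 equiv), CH2Cl2/pH 7 buffer, 0 °C
Reagents that add atoms: none
Why: Oxidative cleavage of the 4-methoxybenzyl ether by DDQ under buffered conditions, to which the silyl ethers and the butenolide are inert.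

Step 15
Reactants: 24 (5R)-5-[(1E,3S,5Z,7S)-3-(TBSO)-2,6-dimethyl-7,8-bis(TESO)octa-1,5-dien-1-yl]-3-(hydroxymethyl)furan-2(5H)-one
Product: 25 (5R)-3-(bromomethyl)-5-[(1E,3S,5Z,7S)-3-(TBSO)-2,6-dimethyl-7,8-bis(TESO)octa-1,5-dien-1-yl]furan-2(5H)-one
Conditions: CBr4, PPh3, 2,6-lutidine (0.5 equiv), CH2Cl2, −20 to 0 °C
Reagents that add atoms: tetrabromomethane, BrC(Br)(Br)Br
Why: Appel bromination of the primary allylic alcohol under cold, buffered conditions that leave the TES ethers intact.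

Step 16
Reactants: 25 (5R)-3-(bromomethyl)-5-[(1E,3S,5Z,7S)-3-(TBSO)-2,6-dimethyl-7,8-bis(TESO)octa-1,5-dien-1-yl]furan-2(5H)-one
Product: 26 (2S,3Z,6S,7E)-8-[(2R)-4-(bromomethyl)-5-oxo-2,5-dihydrofuran-2-yl]-6-(TBSO)-3,7-dimethyl-2-(TESO)octa-3,7-dienal
Conditions: (COCl)2, DMSO, CH2Cl2, −78 to −35 °C; then iPr2NEt, −78 to −20 °C; used at once
Reagents that add atoms: none
Why: Swern oxidation in which chlorodimethylsulfonium chloride cleaves the primary TES ether selectively and oxidises it directly to the aldehyde, the hindered base at low temperature sparing the allylic bromide and the C9 stereocentre.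

Step 17
Reactants: 26 (2S,3Z,6S,7E)-8-[(2R)-4-(bromomethyl)-5-oxo-2,5-dihydrofuran-2-yl]-6-(TBSO)-3,7-dimethyl-2-(TESO)octa-3,7-dienal
Product: 28 (3aR,4R,5S,6Z,9S,10E,11aR)-9-(TBSO)-4-hydroxy-6,10-dimethyl-3-methylidene-5-(TESO)-3a,4,5,8,9,11a-hexahydrocyclodeca[b]furan-2(3H)-one, via allylchromium 27 (not isolated)
Conditions: CrCl2 (8 equiv), degassed THF, rt, 26 added over 12 h to 0.002 molar; aqueous work-up
Reagents that add atoms: none
Why: Intramolecular Nozaki–Hiyama (chromium Barbier) allylation in which divalent chromium turns the allylic bromide into a trivalent allylchromium that adds through C7 to the aldehyde in a closed chair transition state on the butenolide face opposite C5 (6,7-trans lactone), the ring-locked E-type allyl unit giving the 7,8-anti relationship and Felkin–Anh control by the C9 silyloxy group giving the 8,9-anti relationship, so that all three elements converge on 7R,8R while the ten-membered ring and the exocyclic methylene form together and O8 is released free.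

Step 18
Reactants: 28 (3aR,4R,5S,6Z,9S,10E,11aR)-9-(TBSO)-4-hydroxy-6,10-dimethyl-3-methylidene-5-(TESO)-3a,4,5,8,9,11a-hexahydrocyclodeca[b]furan-2(3H)-one; 29 angelic acid
Product: 31 (3aS,4R,5S,6Z,9S,10E,11aR)-9-(TBSO)-6,10-dimethyl-3-methylidene-2-oxo-5-(TESO)-2,3,3a,4,5,8,9,11a-octahydrocyclodeca[b]furan-4-yl (Z)-2-methylbut-2-enoate, via mixed anhydride 30 (not isolated)
Conditions: 29 (5 equiv), 2,4,6-trichlorobenzoyl chloride, Et3N, toluene, rt; then 28, toluene, 80 °C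
Reagents that add atoms: none
Why: Yamaguchi-type esterification through the preformed angelic 2,4,6-trichlorobenzoic mixed anhydride without nucleophilic catalyst acylates the hindered C8 hydroxyl at the less hindered angeloyl carbonyl and avoids Z-to-E isomerisation to the tiglate.

Step 19
Reactants: 31 (3aS,4R,5S,6Z,9S,10E,11aR)-9-(TBSO)-6,10-dimethyl-3-methylidene-2-oxo-5-(TESO)-2,3,3a,4,5,8,9,11a-octahydrocyclodeca[b]furan-4-yl (Z)-2-methylbut-2-enoate
Product: 32 (3aS,4R,5S,6Z,9S,10E,11aR)-9-(TBSO)-5-hydroxy-6,10-dimethyl-3-methylidene-2-oxo-2,3,3a,4,5,8,9,11a-octahydrocyclodeca[b]furan-4-yl (Z)-2-methylbut-2-enoate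
Conditions: PPTS (20 mol%), MeOH/CH2Cl2 (1:1), 0 °C to rt
Reagents that add atoms: none
Why: Acid-catalysed methanolysis removes the secondary TES ether much faster than the secondary TBS ether, and the non-basic medium prevents migration of the angelate.

Step 20
Reactants: 32 (3aS,4R,5S,6Z,9S,10E,11aR)-9-(TBSO)-5-hydroxy-6,10-dimethyl-3-methylidene-2-oxo-2,3,3a,4,5,8,9,11a-octahydrocyclodeca[b]furan-4-yl (Z)-2-methylbut-2-enoate
Product: 33 (3aS,4R,5S,6Z,9S,10E,11aR)-5-acetoxy-9-(TBSO)-6,10-dimethyl-3-methylidene-2-oxo-2,3,3a,4,5,8,9,11a-octahydrocyclodeca[b]furan-4-yl (Z)-2-methylbut-2-enoate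
Conditions: Ac2O, pyridine, DMAP (cat.), CH2Cl2, 0 °C
Reagents that add atoms: acetic anhydride, CC(=O)OC(C)=O
Why: DMAP-catalysed acetylation of the allylic C9 alcohol is fast enough at 0 °C to outrun acyl migration or isomerisation of the angelate.

Step 21
Reactants: 33 (3aS,4R,5S,6Z,9S,10E,11aR)-5-acetoxy-9-(TBSO)-6,10-dimethyl-3-methylidene-2-oxo-2,3,3a,4,5,8,9,11a-octahydrocyclodeca[b]furan-4-yl (Z)-2-methylbut-2-enoate
Product: 34 (3aS,4R,5S,6Z,9S,10E,11aR)-5-acetoxy-9-hydroxy-6,10-dimethyl-3-methylidene-2-oxo-2,3,3a,4,5,8,9,11a-octahydrocyclodeca[b]furan-4-yl (Z)-2-methylbut-2-enoate (CNP0265116.1)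
Conditions: HF·pyridine, pyridine, THF, 0 °C to rt
Reagents that add atoms: none
Why: Fluoride-mediated cleavage of the TBS ether with buffered HF·pyridine is mild enough for both esters and the α-methylene lactone and gives the target.

## Compound list

1 | 2,2-dimethoxyacetaldehyde | COC(OC)C=O | starting material
2 | propanal | CCC=O | starting material
3 | (E)-4,4-dimethoxy-2-methylbut-2-enal | COC(OC)/C=C(\C)C=O | intermediate
4 | (S)-2-hydroxy-1,2,2-triphenylethyl acetate, (S)-HYTRA | CC(=O)O[C@@H](c1ccccc1)C(O)(c1ccccc1)c1ccccc1 | starting material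
5 | bis(bromomagnesium) enolate–alkoxide of 4 | C=C(O[Mg]Br)O[C@@H](c1ccccc1)C(O[Mg]Br)(c1ccccc1)c1ccccc1 | intermediate
6 | (S)-2-hydroxy-1,2,2-triphenylethyl (3S,4E)-3-hydroxy-6,6-dimethoxy-4-methylhex-4-enoate | COC(OC)/C=C(\C)[C@@H](O)CC(=O)O[C@@H](c1ccccc1)C(O)(c1ccccc1)c1ccccc1 | intermediate
7 | (S)-2-hydroxy-1,2,2-triphenylethyl (3S,4E)-3-[(tert-butyldimethylsilyl)oxy]-6,6-dimethoxy-4-methylhex-4-enoate | COC(OC)/C=C(\C)[C@@H](O[Si](C)(C)C(C)(C)C)CC(=O)O[C@@H](c1ccccc1)C(O)(c1ccccc1)c1ccccc1 | intermediate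
8 | (3S,4E)-3-[(tert-butyldimethylsilyl)oxy]-6,6-dimethoxy-4-methylhex-4-en-1-ol | COC(OC)/C=C(\C)[C@@H](O[Si](C)(C)C(C)(C)C)CCO | intermediate
9 | tert-butyl{[(3S,4E)-1-iodo-6,6-dimethoxy-4-methylhex-4-en-3-yl]oxy}dimethylsilane | COC(OC)/C=C(\C)[C@@H](O[Si](C)(C)C(C)(C)C)CC[I] | intermediate
10 | {(3S,4E)-3-[(tert-butyldimethylsilyl)oxy]-6,6-dimethoxy-4-methylhex-4-en-1-yl}triphenylphosphonium iodide | COC(OC)/C=C(\C)[C@@H](O[Si](C)(C)C(C)(C)C)CC[P+](c1ccccc1)(c1ccccc1)c1ccccc1.[I-] | intermediate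
11 | methyl (R)-2,2-dimethyl-1,3-dioxolane-4-carboxylate | COC(=O)[C@H]1COC(C)(C)O1 | starting material
12 | (R)-N-methoxy-N,2,2-trimethyl-1,3-dioxolane-4-carboxamide | CON(C)C(=O)[C@H]1COC(C)(C)O1 | intermediate
13 | (R)-1-(2,2-dimethyl-1,3-dioxolan-4-yl)ethan-1-one | CC(=O)[C@H]1COC(C)(C)O1 | intermediate
14 | {(3S,4E)-3-[(tert-butyldimethylsilyl)oxy]-6,6-dimethoxy-4-methylhex-4-en-1-ylidene}triphenylphosphorane | COC(OC)/C=C(\C)[C@@H](O[Si](C)(C)C(C)(C)C)CC=P(c1ccccc1)(c1ccccc1)c1ccccc1 | intermediate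
15 | (4S)-4-[(2Z,5S,6E)-5-[(tert-butyldimethylsilyl)oxy]-8,8-dimethoxy-6-methylocta-2,6-dien-2-yl]-2,2-dimethyl-1,3-dioxolane | COC(OC)/C=C(\C)[C@@H](O[Si](C)(C)C(C)(C)C)C/C=C(/C)[C@H]1COC(C)(C)O1 | intermediate
16 | (2E,4S,6Z,8S)-4-[(tert-butyldimethylsilyl)oxy]-8,9-dihydroxy-3,7-dimethylnona-2,6-dienal | O=C/C=C(\C)[C@@H](O[Si](C)(C)C(C)(C)C)C/C=C(/C)[C@H](O)CO | intermediate
17 | (2E,4S,6Z,8S)-4-[(tert-butyldimethylsilyl)oxy]-3,7-dimethyl-8,9-bis[(triethylsilyl)oxy]nona-2,6-dienal | O=C/C=C(\C)[C@@H](O[Si](C)(C)C(C)(C)C)C/C=C(/C)[C@H](O[Si](CC)(CC)CC)CO[Si](CC)(CC)CC | intermediate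
18 | 1-methoxy-4-[(prop-2-yn-1-yloxy)methyl]benzene (4-methoxybenzyl propargyl ether) | C#CCOCc1ccc(OC)cc1 | starting material
19 | methyl{3-[(4-methoxybenzyl)oxy]prop-1-yn-1-yl}zinc | C[Zn]C#CCOCc1ccc(OC)cc1 | intermediate
20 | (4R,5E,7S,9Z,11S)-7-[(tert-butyldimethylsilyl)oxy]-1-[(4-methoxybenzyl)oxy]-6,10-dimethyl-11,12-bis[(triethylsilyl)oxy]dodeca-5,9-dien-2-yn-4-ol | O[C@@H](C#CCOCc1ccc(OC)cc1)/C=C(\C)[C@@H](O[Si](C)(C)C(C)(C)C)C/C=C(/C)[C@H](O[Si](CC)(CC)CC)CO[Si](CC)(CC)CC | intermediate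
21 | sodium cyclic alkoxy(vinyl)bis(2-methoxyethoxy)aluminate of 20 (Al on C11, O6–Al bond, H on C7) | [Na+].COCCO[Al-]1(OCCOC)O[C@@H](C=C1COCc1ccc(OC)cc1)/C=C(\C)[C@@H](O[Si](C)(C)C(C)(C)C)C/C=C(/C)[C@H](O[Si](CC)(CC)CC)CO[Si](CC)(CC)CC | intermediate
22 | (2Z,4R,5E,7S,9Z,11S)-7-[(tert-butyldimethylsilyl)oxy]-2-iodo-1-[(4-methoxybenzyl)oxy]-6,10-dimethyl-11,12-bis[(triethylsilyl)oxy]dodeca-2,5,9-trien-4-ol | O[C@@H](/C=C(\[I])COCc1ccc(OC)cc1)/C=C(\C)[C@@H](O[Si](C)(C)C(C)(C)C)C/C=C(/C)[C@H](O[Si](CC)(CC)CC)CO[Si](CC)(CC)CC | intermediate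
23 | (5R)-5-{(1E,3S,5Z,7S)-3-[(tert-butyldimethylsilyl)oxy]-2,6-dimethyl-7,8-bis[(triethylsilyl)oxy]octa-1,5-dien-1-yl}-3-{[(4-methoxybenzyl)oxy]methyl}furan-2(5H)-one | O=C1O[C@@H](C=C1COCc1ccc(OC)cc1)/C=C(\C)[C@@H](O[Si](C)(C)C(C)(C)C)C/C=C(/C)[C@H](O[Si](CC)(CC)CC)CO[Si](CC)(CC)CC | intermediate
24 | (5R)-5-{(1E,3S,5Z,7S)-3-[(tert-butyldimethylsilyl)oxy]-2,6-dimethyl-7,8-bis[(triethylsilyl)oxy]octa-1,5-dien-1-yl}-3-(hydroxymethyl)furan-2(5H)-one | O=C1O[C@@H](C=C1CO)/C=C(\C)[C@@H](O[Si](C)(C)C(C)(C)C)C/C=C(/C)[C@H](O[Si](CC)(CC)CC)CO[Si](CC)(CC)CC | intermediate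
25 | (5R)-3-(bromomethyl)-5-{(1E,3S,5Z,7S)-3-[(tert-butyldimethylsilyl)oxy]-2,6-dimethyl-7,8-bis[(triethylsilyl)oxy]octa-1,5-dien-1-yl}furan-2(5H)-one | O=C1O[C@@H](C=C1CBr)/C=C(\C)[C@@H](O[Si](C)(C)C(C)(C)C)C/C=C(/C)[C@H](O[Si](CC)(CC)CC)CO[Si](CC)(CC)CC | intermediate
26 | (2S,3Z,6S,7E)-8-[(2R)-4-(bromomethyl)-5-oxo-2,5-dihydrofuran-2-yl]-6-[(tert-butyldimethylsilyl)oxy]-3,7-dimethyl-2-[(triethylsilyl)oxy]octa-3,7-dienal | O=C1O[C@@H](C=C1CBr)/C=C(\C)[C@@H](O[Si](C)(C)C(C)(C)C)C/C=C(/C)[C@H](O[Si](CC)(CC)CC)C=O | intermediate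
27 | allylchromium dichloride of 26 (CrCl2 on C13 in place of Br) | O=C1O[C@@H](C=C1C[Cr](Cl)Cl)/C=C(\C)[C@@H](O[Si](C)(C)C(C)(C)C)C/C=C(/C)[C@H](O[Si](CC)(CC)CC)C=O | intermediate
28 | (3aR,4R,5S,6Z,9S,10E,11aR)-9-[(tert-butyldimethylsilyl)oxy]-4-hydroxy-6,10-dimethyl-3-methylidene-5-[(triethylsilyl)oxy]-3a,4,5,8,9,11a-hexahydrocyclodeca[b]furan-2(3H)-one | C=C1C(=O)O[C@@H]2/C=C(\C)[C@@H](O[Si](C)(C)C(C)(C)C)C/C=C(/C)[C@H](O[Si](CC)(CC)CC)[C@H](O)[C@@H]12 | intermediate
29 | angelic acid, (Z)-2-methylbut-2-enoic acid | C/C=C(/C)C(=O)O | starting material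
30 | (Z)-2-methylbut-2-enoic 2,4,6-trichlorobenzoic anhydride | C/C=C(/C)C(=O)OC(=O)c1c(Cl)cc(Cl)cc1Cl | intermediate
31 | (3aS,4R,5S,6Z,9S,10E,11aR)-9-[(tert-butyldimethylsilyl)oxy]-6,10-dimethyl-3-methylidene-2-oxo-5-[(triethylsilyl)oxy]-2,3,3a,4,5,8,9,11a-octahydrocyclodeca[b]furan-4-yl (Z)-2-methylbut-2-enoate | C=C1C(=O)O[C@@H]2/C=C(\C)[C@@H](O[Si](C)(C)C(C)(C)C)C/C=C(/C)[C@H](O[Si](CC)(CC)CC)[C@H](OC(=O)/C(C)=C\C)[C@@H]12 | intermediate
32 | (3aS,4R,5S,6Z,9S,10E,11aR)-9-[(tert-butyldimethylsilyl)oxy]-5-hydroxy-6,10-dimethyl-3-methylidene-2-oxo-2,3,3a,4,5,8,9,11a-octahydrocyclodeca[b]furan-4-yl (Z)-2-methylbut-2-enoate | C=C1C(=O)O[C@@H]2/C=C(\C)[C@@H](O[Si](C)(C)C(C)(C)C)C/C=C(/C)[C@H](O)[C@H](OC(=O)/C(C)=C\C)[C@@H]12 | intermediate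
33 | (3aS,4R,5S,6Z,9S,10E,11aR)-5-acetoxy-9-[(tert-butyldimethylsilyl)oxy]-6,10-dimethyl-3-methylidene-2-oxo-2,3,3a,4,5,8,9,11a-octahydrocyclodeca[b]furan-4-yl (Z)-2-methylbut-2-enoate | C=C1C(=O)O[C@@H]2/C=C(\C)[C@@H](O[Si](C)(C)C(C)(C)C)C/C=C(/C)[C@H](OC(C)=O)[C@H](OC(=O)/C(C)=C\C)[C@@H]12 | intermediate
34 | (3aS,4R,5S,6Z,9S,10E,11aR)-5-acetoxy-9-hydroxy-6,10-dimethyl-3-methylidene-2-oxo-2,3,3a,4,5,8,9,11a-octahydrocyclodeca[b]furan-4-yl (Z)-2-methylbut-2-enoate (CNP0265116.1) | C=C1C(=O)O[C@@H]2/C=C(\C)[C@@H](O)C/C=C(/C)[C@H](OC(C)=O)[C@H](OC(=O)/C(C)=C\C)[C@@H]12 | target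

## Step count and risks

Total step count: 21. Longest linear sequence: 20 (steps 1–6 and 8–21; step 7 is a one-step side branch).

The three steps most likely to fail:

Step 11. The enal is β,β-disubstituted and carries remote stereocentres, so conversion and facial control at C6 are the weak points, and the sense of induction of the chosen ligand antipode must be verified. The fallback sets out from 17 and comes back at 20. The lithium acetylide of 18 (n-BuLi, THF, −78 °C) is added to 17 without stereocontrol to give the C6-epimeric propargylic alcohol mixture F1. MnO2 oxidation gives the cross-conjugated ynone F2. Reduction of F2 with (R)-Alpine-Borane (B-isopinocampheyl-9-borabicyclo[3.3.1]nonane, neat, rt), in which the alkynyl group acts as the small substituent, then returns 20. Reagent-controlled ketone reduction thus replaces catalytic asymmetric carbon–carbon bond formation.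

Step 17. The macrocyclising Barbier reaction can give oligomers, attack through C13 instead of C7, the C8 epimer, or translactonisation of the chromium alkoxide to the 8,12-olide. The fallback sets out from 25 and comes back at 28. Bromide 25 is borylated (B2pin2, Pd2(dba)3 cat., toluene, 50 °C) to the pinacol allylboronate F3. The oxidation of step 16 then gives the boronate aldehyde F4. F4 is cyclised by intramolecular allylboration (toluene, 0.002 molar, 80 °C, optionally Sc(OTf)3 cat.), and hydrolysis of the borate ester gives 28. This is a non-reductive allylation of an isolable, purifiable donor that passes through the same closed chair transition state, so the stereochemical argument is unchanged.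

Step 18. The C8 hydroxyl is hindered (flanked by the silyloxy group and the lactone), angelates isomerise readily to tiglates, and prolonged heating with amine could move the lactone to O8. The fallback sets out from 28 and comes back at 31. Alcohol 28 is esterified with 2-[bis(2,2,2-trifluoroethoxy)phosphoryl]propanoic acid (N,N'-dicyclohexylcarbodiimide, DMAP cat., CH2Cl2, 0 °C) to the phosphonopropionate ester F5. The angelate is then built in place by Still–Gennari olefination with acetaldehyde (KN(SiMe3)2, 18-crown-6, THF, −78 °C), which gives the Z-2-methylbut-2-enoate 31 without ever activating angelic acid.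

## Further compounds

F1 | step 11 | (4RS,5E,7S,9Z,11S)-7-[(tert-butyldimethylsilyl)oxy]-1-[(4-methoxybenzyl)oxy]-6,10-dimethyl-11,12-bis[(triethylsilyl)oxy]dodeca-5,9-dien-2-yn-4-ol (C6-epimeric mixture) | OC(C#CCOCc1ccc(OC)cc1)/C=C(\C)[C@@H](O[Si](C)(C)C(C)(C)C)C/C=C(/C)[C@H](O[Si](CC)(CC)CC)CO[Si](CC)(CC)CC
F2 | step 11 | (5E,7S,9Z,11S)-7-[(tert-butyldimethylsilyl)oxy]-1-[(4-methoxybenzyl)oxy]-6,10-dimethyl-11,12-bis[(triethylsilyl)oxy]dodeca-5,9-dien-2-yn-4-one | O=C(C#CCOCc1ccc(OC)cc1)/C=C(\C)[C@@H](O[Si](C)(C)C(C)(C)C)C/C=C(/C)[C@H](O[Si](CC)(CC)CC)CO[Si](CC)(CC)CC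
F3 | step 17 | (5R)-5-{(1E,3S,5Z,7S)-3-[(tert-butyldimethylsilyl)oxy]-2,6-dimethyl-7,8-bis[(triethylsilyl)oxy]octa-1,5-dien-1-yl}-3-[(4,4,5,5-tetramethyl-1,3,2-dioxaborolan-2-yl)methyl]furan-2(5H)-one | O=C1O[C@@H](C=C1CB2OC(C)(C)C(C)(C)O2)/C=C(\C)[C@@H](O[Si](C)(C)C(C)(C)C)C/C=C(/C)[C@H](O[Si](CC)(CC)CC)CO[Si](CC)(CC)CC
F4 | step 17 | (2S,3Z,6S,7E)-6-[(tert-butyldimethylsilyl)oxy]-3,7-dimethyl-8-{(2R)-5-oxo-4-[(4,4,5,5-tetramethyl-1,3,2-dioxaborolan-2-yl)methyl]-2,5-dihydrofuran-2-yl}-2-[(triethylsilyl)oxy]octa-3,7-dienal | O=C1O[C@@H](C=C1CB2OC(C)(C)C(C)(C)O2)/C=C(\C)[C@@H](O[Si](C)(C)C(C)(C)C)C/C=C(/C)[C@H](O[Si](CC)(CC)CC)C=O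
F5 | step 18 | O8 ester of 28 with 2-[bis(2,2,2-trifluoroethoxy)phosphoryl]propanoic acid (phosphonate α-carbon unassigned) | C=C1C(=O)O[C@@H]2/C=C(\C)[C@@H](O[Si](C)(C)C(C)(C)C)C/C=C(/C)[C@H](O[Si](CC)(CC)CC)[C@H](OC(=O)C(C)P(=O)(OCC(F)(F)F)OCC(F)(F)F)[C@@H]12
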